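**Strategy.** The route rests on cutting the bond between the guaiacyl ring and C2 of the 3,7-dioxabicyclo[3.3.0]octane. C2 is an acetal-type carbon (bonded to ring oxygen O3) beside the oxygenated bridgehead C1, and its aryl group is cis to the C1 oxygen. The key step uses this: a 1,2-anhydro (oxirane) acetal spanning C1–C2, formed in the flask from a lactol diol, is opened by an arylzinc whose zinc binds the C1 alkoxide and hands the aryl to C2 on the same face. One operation joins the fragments, sets C2 and frees the C1 hydroxyl for acetylation. The precursor is a veratryl-bearing bicyclic lactol with no second aryl group.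

Key step: step 6

Remark: atoms are numbered as in 3,7-dioxabicyclo[3.3.0]octane (C1 acetoxy bridgehead, C2 guaiacyl carbon, C5 bridgehead CH, C6 veratryl carbon); lactol 10 and chloride 13 are taken as anomeric mixtures, and the antipode of the chromium ligand in step 2 is assumed to be the one that gives the (S)-carbinol, to be confirmed on the first batch.

**Step 1**
Reactants: 1 3-methylenedihydrofuran-2(3H)-one (α-methylene-γ-butyrolactone)
Product: 3 3-(bromomethyl)furan-2(5H)-one, via dibromide 2 (not isolated)
Conditions: Br2, CH2Cl2, 0 °C; then i-Pr2NEt, 0 °C → rt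
Reagents that add atoms: bromine (BrBr)
Why: Bromine addition to the exocyclic alkene followed by E2 loss of HBr from the tertiary α-bromide and a ring β-hydrogen (bromination–dehydrobromination) should give the conjugated butenolide with the allylic bromide intact.

**Step 2**
Reactants: 3 3-(bromomethyl)furan-2(5H)-one; 4 3,4-dimethoxybenzaldehyde
Product: 6 (R)-4-[(S)-(3,4-dimethoxyphenyl)(hydroxy)methyl]-3-methylenedihydrofuran-2(3H)-one, via trimethylsilyl ether 5 (not isolated)
Conditions: CrCl2 (10 mol %), chiral carbazole-bis(oxazoline) ligand (12 mol %), Mn, TMSCl, THF, 0 °C → rt; then 1 M HCl, THF, 0 °C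
Reagents that add atoms: none
Why: Catalytic asymmetric Nozaki–Hiyama–Kishi allylation, in which the allylchromium from 3 adds through its ring γ-carbon in a closed chair transition state (ring CH2O E-disposed), should give the anti-type pair C5 (R)/C6 (S) with the ligand choosing the aldehyde face, and the silyl ether 5 formed by catalyst turnover is cleaved on acidic work-up.

**Step 3**
Reactants: 6 (R)-4-[(S)-(3,4-dimethoxyphenyl)(hydroxy)methyl]-3-methylenedihydrofuran-2(3H)-one
Product: 7 (3S,4R)-4-[(S)-(3,4-dimethoxyphenyl)(hydroxy)methyl]-3-hydroxy-3-(hydroxymethyl)dihydrofuran-2(3H)-one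
Conditions: OsO4 (2 mol %), NMO, acetone/H2O, rt
Reagents that add atoms: N-methylmorpholine N-oxide (C[N+]1([O-])CCOCC1); water (O)
Why: Osmium-catalysed syn dihydroxylation of the exocyclic alkene from the lactone face anti to the bulky C4 side chain should set the tertiary carbinol (future C1, 3S), placing its oxygen trans and the new CH2OH cis to the aryl carbinol arm.

**Step 4**
Reactants: 7 (3S,4R)-4-[(S)-(3,4-dimethoxyphenyl)(hydroxy)methyl]-3-hydroxy-3-(hydroxymethyl)dihydrofuran-2(3H)-one
Product: 9 (1S,5R,6S)-6-(3,4-dimethoxyphenyl)-1-hydroxy-3,7-dioxabicyclo[3.3.0]octan-2-one, via primary tosylate 8 (not isolated)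
Conditions: TsCl (1.1 equiv), pyridine, 0 °C → rt; then 60 °C
Reagents that add atoms: none
Why: Selective sulfonylation of the primary hydroxyl and intramolecular Williamson-type 5-exo-tet displacement by the benzylic hydroxyl should close the tetrahydrofuran ring with retention at C6, the cis ring fusion following from the cis CH2OTs/carbinol arrangement set in step 3.

**Step 5**
Reactants: 9 (1S,5R,6S)-6-(3,4-dimethoxyphenyl)-1-hydroxy-3,7-dioxabicyclo[3.3.0]octan-2-one
Product: 10 (1S,5R,6S)-6-(3,4-dimethoxyphenyl)-3,7-dioxabicyclo[3.3.0]octane-1,2-diol (lactol)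
Conditions: DIBAL-H (2.5 equiv), CH2Cl2, −78 °C; aq. Rochelle salt
Reagents that add atoms: none
Why: DIBAL-H partial reduction of the γ-lactone should stop at the aluminium hemiacetal at −78 °C, with the tertiary hydroxyl carried as its aluminium alkoxide, and no stereocentre of 9 is touched.

**Step 6**
Reactants: 10 (1S,5R,6S)-6-(3,4-dimethoxyphenyl)-3,7-dioxabicyclo[3.3.0]octane-1,2-diol; 11 [4-(benzyloxy)-3-methoxyphenyl]boronic acid
Product: 15 (1S,2R,5R,6S)-2-[4-(benzyloxy)-3-methoxyphenyl]-6-(3,4-dimethoxyphenyl)-3,7-dioxabicyclo[3.3.0]octan-1-ol, via arylethylzinc 12 (not isolated), via anomeric chloride 13 (not isolated), via 1,2-anhydro oxirane 14 (not isolated)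
Conditions: 11, Et2Zn, toluene, 60 °C (gives 12); separately 10, 1-chloro-N,N,2-trimethylpropenylamine, CH2Cl2, 0 °C, evaporate; add to 12, toluene, 0 °C → rt; aq. NH4Cl
Reagents that add atoms: none
Why: The chloro-enamine converts the hemiacetal hydroxyl of 10 into anomeric chloride 13 under neutral conditions; on addition to 12 the C1 hydroxyl is deprotonated and the zinc alkoxide displaces chloride to give the exo oxirane 14, which zinc reopens at the acetal carbon C2 to an oxocarbenium ion paired with an aryl(alkoxy)zinc species. The aryl group then moves from zinc to C2 on the face that carries the C1 oxygen; the closest known reaction type is the 1,2-cis C-arylation of 1,2-anhydro sugars with arylzinc reagents made from arylboronic acids and diethylzinc, with organozinc arylation of glycosyl halides as a second precedent. No ring of the product is closed here; the transient oxirane closes 3-exo-tet and reopens. The new stereocentre C2 (R) is controlled by this internal delivery from the C1–O–Zn tether, reinforced by the convex face of the cis-fused bicycle, so aryl and C1–OH should end up cis. The step needs aryl rather than ethyl transfer (sp2 groups leave mixed arylalkylzincs faster), syn rather than anti opening (secured by the covalent tether and the absence of a participating acyl group on C1) and activation of the lactol rather than the tertiary alcohol (secured by the higher reactivity of the hemiacetal hydroxyl). The mild zinc Lewis acid should leave the C6 benzylic ether configuration intact.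

**Step 7**
Reactants: 15 (1S,2R,5R,6S)-2-[4-(benzyloxy)-3-methoxyphenyl]-6-(3,4-dimethoxyphenyl)-3,7-dioxabicyclo[3.3.0]octan-1-ol
Product: 16 (1S,2R,5R,6S)-2-[4-(benzyloxy)-3-methoxyphenyl]-6-(3,4-dimethoxyphenyl)-3,7-dioxabicyclo[3.3.0]oct-1-yl acetate
Conditions: Ac2O, DMAP, Et3N, CH2Cl2, 40 °C
Reagents that add atoms: acetic anhydride (CC(=O)OC(C)=O)
Why: DMAP-catalysed acylation should esterify the hindered tertiary alcohol under acid-free conditions, so the two benzylic ether centres are not epimerised.

**Step 8**
Reactants: 16 (1S,2R,5R,6S)-2-[4-(benzyloxy)-3-methoxyphenyl]-6-(3,4-dimethoxyphenyl)-3,7-dioxabicyclo[3.3.0]oct-1-yl acetate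
Product: 17 (1S,2R,5R,6S)-6-(3,4-dimethoxyphenyl)-2-(4-hydroxy-3-methoxyphenyl)-3,7-dioxabicyclo[3.3.0]oct-1-yl acetate (CNP0107105.1)
Conditions: H2 (1 atm), 10% Pd/C, EtOAc, rt
Reagents that add atoms: none
Why: Neutral hydrogenolysis of the aryl benzyl ether, stopped at full conversion, should free the phenol while the slower-reacting ring benzylic C–O bonds and the tertiary acetate remain.

**Compound list**
1 | 3-methylenedihydrofuran-2(3H)-one | C=C1CCOC1=O | starting material
2 | 3-bromo-3-(bromomethyl)dihydrofuran-2(3H)-one (racemic) | BrCC1(Br)CCOC1=O | intermediate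
3 | 3-(bromomethyl)furan-2(5H)-one | BrCC1=CCOC1=O | intermediate
4 | 3,4-dimethoxybenzaldehyde | COc1ccc(C=O)cc1OC | starting material
5 | (R)-4-[(S)-(3,4-dimethoxyphenyl)(trimethylsilyloxy)methyl]-3-methylenedihydrofuran-2(3H)-one | C=C1C(=O)OC[C@@H]1[C@H](O[Si](C)(C)C)c1ccc(OC)c(OC)c1 | intermediate
6 | (R)-4-[(S)-(3,4-dimethoxyphenyl)(hydroxy)methyl]-3-methylenedihydrofuran-2(3H)-one | C=C1C(=O)OC[C@@H]1[C@H](O)c1ccc(OC)c(OC)c1 | intermediate
7 | (3S,4R)-4-[(S)-(3,4-dimethoxyphenyl)(hydroxy)methyl]-3-hydroxy-3-(hydroxymethyl)dihydrofuran-2(3H)-one | O=C1OC[C@H]([C@H](O)c2ccc(OC)c(OC)c2)[C@]1(O)CO | intermediate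
8 | primary p-toluenesulfonate of 7 | O=C1OC[C@H]([C@H](O)c2ccc(OC)c(OC)c2)[C@]1(O)COS(=O)(=O)c1ccc(C)cc1 | intermediate
9 | (1S,5R,6S)-6-(3,4-dimethoxyphenyl)-1-hydroxy-3,7-dioxabicyclo[3.3.0]octan-2-one | O=C1OC[C@@H]2[C@@H](c3ccc(OC)c(OC)c3)OC[C@]12O | intermediate
10 | (1S,5R,6S)-6-(3,4-dimethoxyphenyl)-3,7-dioxabicyclo[3.3.0]octane-1,2-diol (anomeric mixture at C2) | OC1OC[C@@H]2[C@@H](c3ccc(OC)c(OC)c3)OC[C@]12O | intermediate
11 | [4-(benzyloxy)-3-methoxyphenyl]boronic acid | COc1cc(B(O)O)ccc1OCc1ccccc1 | starting material
12 | [4-(benzyloxy)-3-methoxyphenyl](ethyl)zinc | CC[Zn]c1ccc(OCc2ccccc2)c(OC)c1 | intermediate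
13 | (1S,5R,6S)-2-chloro-6-(3,4-dimethoxyphenyl)-3,7-dioxabicyclo[3.3.0]octan-1-ol (anomeric mixture) | ClC1OC[C@@H]2[C@@H](c3ccc(OC)c(OC)c3)OC[C@]12O | intermediate
14 | (1S,2R,5R,6S)-6-(3,4-dimethoxyphenyl)-1,2-epoxy-3,7-dioxabicyclo[3.3.0]octane (oxirane on the convex face) | [C@H]12OC[C@@H]3[C@@H](c4ccc(OC)c(OC)c4)OC[C@]13O2 | intermediate
15 | (1S,2R,5R,6S)-2-[4-(benzyloxy)-3-methoxyphenyl]-6-(3,4-dimethoxyphenyl)-3,7-dioxabicyclo[3.3.0]octan-1-ol | COc1cc([C@H]2OC[C@@H]3[C@@H](c4ccc(OC)c(OC)c4)OC[C@]23O)ccc1OCc1ccccc1 | intermediate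
16 | (1S,2R,5R,6S)-2-[4-(benzyloxy)-3-methoxyphenyl]-6-(3,4-dimethoxyphenyl)-3,7-dioxabicyclo[3.3.0]oct-1-yl acetate | COc1cc([C@H]2OC[C@@H]3[C@@H](c4ccc(OC)c(OC)c4)OC[C@]23OC(C)=O)ccc1OCc1ccccc1 | intermediate
17 | (1S,2R,5R,6S)-6-(3,4-dimethoxyphenyl)-2-(4-hydroxy-3-methoxyphenyl)-3,7-dioxabicyclo[3.3.0]oct-1-yl acetate | COc1cc([C@H]2OC[C@@H]3[C@@H](c4ccc(OC)c(OC)c4)OC[C@]23OC(C)=O)ccc1O | target

**Step count.** Total: 8 steps. Longest linear sequence: 8 steps (1 → 17); boronic acid 11 enters at step 6.

**Steps most likely to fail**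

Step 6 (key step). The activation may also touch the tertiary C1 hydroxyl, the oxirane may be opened from the face opposite the C1 oxygen, ethyl may be transferred in place of aryl, or the Lewis acid may epimerise C6. The fallback sets out from lactol 10 and boronic acid 11. Selective acetylation of the hemiacetal hydroxyl (Ac2O, pyridine, 0 °C) would give the anomeric monoacetate F1, and 11 with KHF2 (MeOH/H2O) would give the potassium aryltrifluoroborate F2. BF3·OEt2 (MeCN, −30 → 0 °C) would ionise F1 to the C2 oxocarbenium ion and convert F2 into an aryldifluoroborane that is bound by the free C1 hydroxyl and transfers aryl to the same face. This is a boron-tethered oxocarbenium arylation, related to the known BF3-promoted additions of organotrifluoroborates to cyclic acetals and to hydroxyl-directed boronate additions to cyclic N-acyliminium ions. It returns to the route at alcohol 15.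

Step 4. Displacement at the neopentyl-type CH2OTs may be slow, so that acyl migration of the lactone to the benzylic hydroxyl (translactonisation, which would lead to the wrong bicyclic lactone) or closure by the tertiary hydroxyl competes. The fallback sets out from triol 7. Mitsunobu dehydration of the primary/tertiary 1,2-diol (PPh3, DIAD, THF, 0 °C) would give the spiro-epoxide F3. Mild acid (CSA cat., CH2Cl2, 0 °C) would then let the benzylic hydroxyl open the oxirane at its CH2 terminus; attack at the quaternary carbon would need an oxetane and is not expected. This returns to the route at hydroxy lactone 9 without any basic conditions.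

Step 2. Enantio- or diastereofacial control may be insufficient with the electron-rich aldehyde and the cyclic allyl bromide. The fallback sets out from bromide 3 and aldehyde 4. Palladium-catalysed borylation of 3 (B2pin2, Pd2(dba)3, DMSO, 50 °C) would give the allylboronate F4. Allylboration of 4 catalysed by a chiral BINOL-derived phosphoric acid (toluene, −30 °C) goes through a closed chair transition state with the same anti-type outcome, and after aqueous work-up returns to the route at alcohol 6.

**Further compounds**
F1 | step 6 | (1S,5R,6S)-6-(3,4-dimethoxyphenyl)-1-hydroxy-3,7-dioxabicyclo[3.3.0]oct-2-yl acetate (anomeric mixture) | CC(=O)OC1OC[C@@H]2[C@@H](c3ccc(OC)c(OC)c3)OC[C@]12O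
F2 | step 6 | potassium [4-(benzyloxy)-3-methoxyphenyl]trifluoroborate | [K+].F[B-](F)(F)c1ccc(OCc2ccccc2)c(OC)c1
F3 | step 4 | (3S,7R)-7-[(S)-(3,4-dimethoxyphenyl)(hydroxy)methyl]-1,5-dioxaspiro[2.4]heptan-4-one | O=C1OC[C@H]([C@H](O)c2ccc(OC)c(OC)c2)[C@]12CO2
F4 | step 2 | 3-[(4,4,5,5-tetramethyl-1,3,2-dioxaborolan-2-yl)methyl]furan-2(5H)-one | CC1(C)OB(CC2=CCOC2=O)OC1(C)C
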